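The target is made from starting material and lost again, so what stands at the end is a balance. I kept a ledger of the solid substrate, the limiting reagent, since the gas is held.

solid substrate 2.0 × 10⁻⁴ M; gas phase 0.0097 mM (held); time 1.5 min

    gas phase ⇌ dissolved gas, rate k1*(csat - [dissolved gas]) (k1 = 31 s⁻¹, csat = 0.0097 mM)
    starting material + dissolved gas → target (k2 = 4800 M⁻¹ s⁻¹)
    dissolved gas + target → over-reacted product (k3 = 7300 M⁻¹ s⁻¹)
    solid substrate ⇌ starting material, rate k4*(cs4 - [starting material]) while solid is left; crystals form when [starting material] > cs4 (cs4 = 0.12 mM, k4 = 0.015 s⁻¹)
    target → over-reaction product (k5 = 0.021 s⁻¹)

- given per volume of solution although it is solid: solid substrate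
- at the start none of the gas is dissolved
- at the start none of the solid substrate is in solution
- run time (flask): 1.5 min

* how much target there is at 1.5 min, in percent of the solid substrate charged
* the change that raises the amount of target at 1.5 min, in percent of the solid substrate charged most ("none" if none brings more than 2 percentage points) (green / red / violet / teal / none)
* amount of target at 1.5 min, in percent of the solid substrate charged, after green

- green: doubling the saturation concentration of gas phase, all else as stated
- red: doubling the dissolution coefficient of step 4, all else as stated
- violet: doubling the solubility in step 4, all else as stated
- teal: doubling the transfer coefficient of step 1, all else as stated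

Transfer runs at 31 s⁻¹, faster than the gas steps could use gas even on the whole charge, 1.46 s⁻¹. So I held dissolved gas at saturation, which makes its steps pseudo-first-order: starting material goes at 0.0466 s⁻¹, and target at 0.0918 s⁻¹, step 5 included. Solubility is 60.0% of the charge. An empty solution gave a first standing share of starting material of 19.3%; put back, that gave 13.1%, and the rounds closed on 14.6%.

Target then stands at the plateau fraction, its steady level as a part of the solubility, 12.4%. Starting material nears its standing share on a time of about 16.2 s and target follows on about 10.9 s, together less than the run, and I reckoned the solid to last 2.45 min, longer than the run. So I committed to 7.41% of the charge as target. The books: 61.3% dissolved, 38.7% still solid, and 39.2% passed on, as 30.3% over-reacted product and 8.97% over-reaction product.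

Reckoned the same way, green gave 4.77%. Red gave 11.9%, with a reckoned solid life of 1.52 min. Violet, in my reckoning, doubled the plateau amount but halved the solid's life, leaving 16.5 s of decay and 10.6%. Teal left the reckoned plateau alone. My choice was red.

The forecast, reasoning that “the dissolved gas stays essentially at saturation”, gave 7.4%, red and 4.8%.

The flask gave 7.36%, 4.78% after green, and red as the best change, worth 3.7 percentage points. At 1.50 min starting material was made 1.01 times as fast as it was used up. At 3.00 min, later than the reckoned life of the solid, target in this flask read 2.35%, less than the plateau fraction gives.

In the neighbour flask charged with 8.0 × 10⁻⁴ M of solid substrate, the plateau fraction holds no term for the charge, and as a part of the solubility it came to 1.85% of that larger charge. That flask gave 1.84%.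

(The rate constants are those of an exercise; no experiment stands behind them.)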